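## Retrosynthetic overview

1. Target ⇐ its octabenzyl ether; global O‑debenzylation comes last, and benzyl is chosen because it is removed without hydrogenating the stilbene.
2. Dihydrofuran ring of unit A (the ring with the 4‑hydroxyphenyl and styryl groups, formed second) ⇐ new asymmetric [4+1] annulation of an ortho‑quinone methide (C3–C3a already in place) with a chiral sulfonium benzylide; it forms C2–C3 and O1–C2 and sets both stereocentres.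
3. Ortho‑quinone methide precursor of unit A ⇐ aryllithium from the 6‑bromo dihydrobenzofuran of unit B + a stilbene salicylaldehyde (Heck reaction).
4. Dihydrofuran ring of unit B (the ring with the catechol and resorcinol aryl groups, formed first) ⇐ the same [4+1] annulation with the enantiomeric sulfide, on the ortho‑quinone methide from a bromosalicylaldehyde and a 3,5‑bis(benzyloxy)phenyl Grignard reagent.
5. Both salicylaldehydes ⇐ 4‑bromo‑2,6‑difluorobenzaldehyde (double SNAr, chelation‑controlled mono‑debenzylation); both sulfides ⇐ the two limonene enantiomers.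

Assumption: the isothiocineole ylides in the new annulation follow a steric model (aryl syn to the sulfur lone pair, attack anti to the gem‑dimethyl carbon, inversion on ring closure); a model run shows which sulfide enantiomer delivers each ring as drawn.

## Route

Step 1
Reactants: 1 4‑bromo‑2,6‑difluorobenzaldehyde
Product: 2 2,6‑bis(benzyloxy)‑4‑bromobenzaldehyde
Conditions: BnOH (2.2 equiv), NaH (2.2 equiv), THF, 0 °C → rt
Reagents that add atoms: benzyl alcohol, OCc1ccccc1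
Why: Twofold nucleophilic aromatic substitution (SNAr), in which both fluorides sit ortho to the formyl group and are displaced by benzyl oxide through Meisenheimer intermediates much faster than the para bromide, which is kept as the later coupling handle.

Step 2
Reactants: 2 2,6‑bis(benzyloxy)‑4‑bromobenzaldehyde
Product: 3 2‑(benzyloxy)‑4‑bromo‑6‑hydroxybenzaldehyde
Conditions: MgBr2·OEt2 (1.5 equiv), toluene/Et2O, 70 °C; then 1 M HCl
Reagents that add atoms: none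
Why: Chelation‑controlled Lewis acid ether cleavage, in which magnesium bridges the formyl oxygen and one ortho benzyloxy oxygen so that bromide removes only that benzyl group by SN2, and the magnesium phenoxide chelate that results blocks cleavage of the second ether.

Step 3
Reactants: 3 2‑(benzyloxy)‑4‑bromo‑6‑hydroxybenzaldehyde; 4 1,3‑bis(benzyloxy)‑5‑bromobenzene
Product: 6 rac‑[2‑(benzyloxy)‑4‑bromo‑6‑hydroxyphenyl][3,5‑bis(benzyloxy)phenyl]methanol, via aryl Grignard reagent 5 (not isolated)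
Conditions: 4, Mg, THF, reflux (gives 5); 3, NaH (1.0 equiv), THF, 0 °C; then 5 (1.3 equiv), −20 °C → rt; aq NH4Cl
Reagents that add atoms: magnesium (enters intermediate 5 only), [Mg]
Why: Grignard 1,2‑addition to the aldehyde of the preformed sodium phenoxide (so only one equivalent of 5 is spent), giving a racemic carbinol centre that is erased again in step 7.

Step 4
Reactants: 6 rac‑[2‑(benzyloxy)‑4‑bromo‑6‑hydroxyphenyl][3,5‑bis(benzyloxy)phenyl]methanol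
Product: 7 rac‑3‑(benzyloxy)‑5‑bromo‑2‑{[3,5‑bis(benzyloxy)phenyl](4‑methylbenzenesulfonyl)methyl}phenol
Conditions: p‑TolSO2H (1.5 equiv), CH2Cl2, rt
Reagents that add atoms: 4‑methylbenzenesulfinic acid, Cc1ccc(cc1)S(=O)O
Why: Acid‑promoted SN1 substitution, in which the benzhydrol ionises to the cation stabilised by the ortho hydroxy and ortho benzyloxy groups (a protonated ortho‑quinone methide) and sulfinate traps it at sulfur, giving the stable sulfone that serves as base‑triggered ortho‑quinone methide precursor.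

Step 5
Reactants: 8 limonene (enantiomer as required)
Product: 9 4,7,7‑trimethyl‑6‑thiabicyclo[3.2.1]oct‑3‑ene (isothiocineole)
Conditions: S8, γ‑terpinene, neat, 110 °C; distillation
Reagents that add atoms: sulfur, S1SSSSSSS1
Why: Known one‑step thermal sulfuration of limonene, in which sulfur bonds to the isopropenyl carbon and to the ring allylic carbon and bridges them, so the limonene stereocentre is kept and dictates the only possible configuration at the new C–S bridgehead (γ‑terpinene acts as hydrogen donor).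

Step 6
Reactants: 9 isothiocineole; 10 1,2‑bis(benzyloxy)‑4‑(chloromethyl)benzene
Product: 11 6‑[3,4‑bis(benzyloxy)benzyl]‑4,7,7‑trimethyl‑6‑thiabicyclo[3.2.1]oct‑3‑en‑6‑ium tetrafluoroborate (benzyl group exo, syn to the one‑carbon bridge)
Conditions: AgBF4 (1.05 equiv), CH2Cl2, −20 °C → rt, dark
Reagents that add atoms: silver tetrafluoroborate, [Ag+].F[B-](F)(F)F
Why: Silver‑assisted S‑alkylation (sulfonium salt formation), in which AgBF4 abstracts chloride from the electron‑rich benzylic chloride and the sulfide captures the benzylic carbon on its less hindered exo lone pair, so one diastereomer at sulfur forms.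

Step 7
Reactants: 7 rac‑3‑(benzyloxy)‑5‑bromo‑2‑{[3,5‑bis(benzyloxy)phenyl](4‑methylbenzenesulfonyl)methyl}phenol; 11 6‑[3,4‑bis(benzyloxy)benzyl]‑4,7,7‑trimethyl‑6‑thiabicyclo[3.2.1]oct‑3‑en‑6‑ium tetrafluoroborate
Product: 14 (2S,3S)‑4‑(benzyloxy)‑6‑bromo‑2‑[3,4‑bis(benzyloxy)phenyl]‑3‑[3,5‑bis(benzyloxy)phenyl]‑2,3‑dihydro‑1‑benzofuran, via ortho‑quinone methide 12 (not isolated), via sulfonium ylide 13 (not isolated)
Conditions: 11 (1.3 equiv, enantiomer that gives 2S,3S), Cs2CO3 (3 equiv), CH2Cl2, −20 → 0 °C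
Reagents that add atoms: none
Why: Proposed new method: asymmetric formal [4+1] annulation of an ortho‑quinone methide with a semi‑stabilised chiral sulfonium benzylide, in which Cs2CO3 deprotonates the phenol of 7 (which expels sulfinate to give ortho‑quinone methide 12) and converts 11 into ylide 13, the ylide carbon (aryl syn to the sulfur lone pair, one face shielded by the gem‑dimethyl carbon of the bicycle) adds 1,4 to the exocyclic carbon of 12 to form the C2–C3 bond and restore the phenoxide, and the phenoxide then displaces the sulfide by 5‑exo‑tet SN2 with inversion to form the O1–C2 bond, so that C2 is set (S) by reagent control and C3 (S) by the faster closure of the betaine that leads to the trans ring (any cis isomer is removed by chromatography and not epimerised, and sulfide 9 is recovered); the closest known reactions are the Corey–Chaykovsky‑type [4+1] annulation of ortho‑quinone methides with carbonyl‑stabilised sulfonium or ammonium ylides and the asymmetric epoxidation, aziridination and cyclopropanation with isothiocineole‑derived benzylsulfonium ylides.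

Step 8
Reactants: 3 2‑(benzyloxy)‑4‑bromo‑6‑hydroxybenzaldehyde; 15 1‑(benzyloxy)‑4‑ethenylbenzene
Product: 16 2‑(benzyloxy)‑4‑{(E)‑2‑[4‑(benzyloxy)phenyl]ethenyl}‑6‑hydroxybenzaldehyde
Conditions: Pd(OAc)2 (3 mol%), P(o‑tol)3 (6 mol%), Et3N, DMF, 90 °C
Reagents that add atoms: none
Why: Mizoroki–Heck reaction, in which zerovalent palladium inserts into the C–Br bond activated by the para formyl group and syn carbopalladation of the styrene followed by syn β‑hydride elimination gives the E stilbene, the free phenol and the aldehyde being tolerated.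

Step 9
Reactants: 14 (2S,3S)‑4‑(benzyloxy)‑6‑bromo‑2‑[3,4‑bis(benzyloxy)phenyl]‑3‑[3,5‑bis(benzyloxy)phenyl]‑2,3‑dihydro‑1‑benzofuran; 16 2‑(benzyloxy)‑4‑{(E)‑2‑[4‑(benzyloxy)phenyl]ethenyl}‑6‑hydroxybenzaldehyde
Product: 18 [2‑(benzyloxy)‑4‑{(E)‑2‑[4‑(benzyloxy)phenyl]ethenyl}‑6‑hydroxyphenyl]{(2S,3S)‑4‑(benzyloxy)‑2‑[3,4‑bis(benzyloxy)phenyl]‑3‑[3,5‑bis(benzyloxy)phenyl]‑2,3‑dihydro‑1‑benzofuran‑6‑yl}methanol (both carbinol epimers), via aryllithium 17 (not isolated)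
Conditions: 14, n‑BuLi (1.05 equiv), THF, −78 °C (gives 17); 16, NaH (1.0 equiv), THF, 0 °C, then added to 17 at −78 → −40 °C; aq NH4Cl
Reagents that add atoms: n‑butyllithium (its lithium enters intermediate 17 only), [Li]CCCC
Why: Bromine–lithium exchange at −78 °C outruns deprotonation of the ring C–H bonds, and the aryllithium then adds 1,2 to the aldehyde of the preformed sodium phenoxide (so none is lost to the phenol), giving a carbinol mixture that is erased in step 13 while the two existing stereocentres are not touched.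

Step 10
Reactants: 18 [2‑(benzyloxy)‑4‑{(E)‑2‑[4‑(benzyloxy)phenyl]ethenyl}‑6‑hydroxyphenyl]{(2S,3S)‑4‑(benzyloxy)‑2‑[3,4‑bis(benzyloxy)phenyl]‑3‑[3,5‑bis(benzyloxy)phenyl]‑2,3‑dihydro‑1‑benzofuran‑6‑yl}methanol
Product: 19 3‑(benzyloxy)‑5‑{(E)‑2‑[4‑(benzyloxy)phenyl]ethenyl}‑2‑[{(2S,3S)‑4‑(benzyloxy)‑2‑[3,4‑bis(benzyloxy)phenyl]‑3‑[3,5‑bis(benzyloxy)phenyl]‑2,3‑dihydro‑1‑benzofuran‑6‑yl}(4‑methylbenzenesulfonyl)methyl]phenol (both epimers at the sulfonyl carbon)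
Conditions: p‑TolSO2H (1.5 equiv), CH2Cl2, rt, dark
Reagents that add atoms: 4‑methylbenzenesulfinic acid, Cc1ccc(cc1)S(=O)O
Why: The same acid‑promoted SN1 sulfinate substitution as in step 4, through the benzhydryl cation stabilised by the ortho hydroxy and ortho benzyloxy groups, with the stilbene and the existing dihydrobenzofuran inert to the weak acid.

Step 11
Reactants: 20 limonene
Product: 21 4,7,7‑trimethyl‑6‑thiabicyclo[3.2.1]oct‑3‑ene (isothiocineole)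
Conditions: S8, γ‑terpinene, neat, 110 °C; distillation
Reagents that add atoms: sulfur, S1SSSSSSS1
Why: The same known thermal sulfuration of limonene as in step 5, applied to the other limonene enantiomer, so the retained stereocentre again fixes the configuration of the C–S bridgehead.

Step 12
Reactants: 21 isothiocineole; 22 1‑(benzyloxy)‑4‑(chloromethyl)benzene
Product: 23 6‑[4‑(benzyloxy)benzyl]‑4,7,7‑trimethyl‑6‑thiabicyclo[3.2.1]oct‑3‑en‑6‑ium tetrafluoroborate (benzyl group exo, syn to the one‑carbon bridge)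
Conditions: AgBF4 (1.05 equiv), CH2Cl2, −20 °C → rt, dark
Reagents that add atoms: silver tetrafluoroborate, [Ag+].F[B-](F)(F)F
Why: The same silver‑assisted S‑alkylation as in step 6, on the exo lone pair of the sulfide, giving one sulfonium diastereomer.

Step 13
Reactants: 19 3‑(benzyloxy)‑5‑{(E)‑2‑[4‑(benzyloxy)phenyl]ethenyl}‑2‑[{(2S,3S)‑4‑(benzyloxy)‑2‑[3,4‑bis(benzyloxy)phenyl]‑3‑[3,5‑bis(benzyloxy)phenyl]‑2,3‑dihydro‑1‑benzofuran‑6‑yl}(4‑methylbenzenesulfonyl)methyl]phenol; 23 6‑[4‑(benzyloxy)benzyl]‑4,7,7‑trimethyl‑6‑thiabicyclo[3.2.1]oct‑3‑en‑6‑ium tetrafluoroborate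
Product: 26 (2R,3R)‑4‑(benzyloxy)‑2‑[4‑(benzyloxy)phenyl]‑6‑{(E)‑2‑[4‑(benzyloxy)phenyl]ethenyl}‑3‑{(2S,3S)‑4‑(benzyloxy)‑2‑[3,4‑bis(benzyloxy)phenyl]‑3‑[3,5‑bis(benzyloxy)phenyl]‑2,3‑dihydro‑1‑benzofuran‑6‑yl}‑2,3‑dihydro‑1‑benzofuran, via ortho‑quinone methide 24 (not isolated), via sulfonium ylide 25 (not isolated)
Conditions: 23 (1.3 equiv, enantiomer that gives 2R,3R), Cs2CO3 (3 equiv), CH2Cl2, −20 → 0 °C, dark
Reagents that add atoms: none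
Why: Proposed new method: the same asymmetric [4+1] annulation as in step 7, now between ylide 25 from salt 23 and ortho‑quinone methide 24 released from 19 by Cs2CO3, in which 1,4‑addition of the ylide carbon forms C2–C3 (the only addition that restores the arene, so the styryl group does not compete) and 5‑exo‑tet SN2 closure with inversion forms O1–C2 and releases sulfide 21, and because the existing stereocentres lie five bonds from the reacting carbon the new (2R,3R) trans ring is set by reagent control (the minor sense gives a separable diastereomer); the closest known reactions are those named in step 7.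

Step 14
Reactants: 26 (2R,3R)‑4‑(benzyloxy)‑2‑[4‑(benzyloxy)phenyl]‑6‑{(E)‑2‑[4‑(benzyloxy)phenyl]ethenyl}‑3‑{(2S,3S)‑4‑(benzyloxy)‑2‑[3,4‑bis(benzyloxy)phenyl]‑3‑[3,5‑bis(benzyloxy)phenyl]‑2,3‑dihydro‑1‑benzofuran‑6‑yl}‑2,3‑dihydro‑1‑benzofuran
Product: 27 (2R,3R)‑3‑[(2S,3S)‑2‑(3,4‑dihydroxyphenyl)‑3‑(3,5‑dihydroxyphenyl)‑4‑hydroxy‑2,3‑dihydro‑1‑benzofuran‑6‑yl]‑2‑(4‑hydroxyphenyl)‑6‑[(E)‑2‑(4‑hydroxyphenyl)ethenyl]‑2,3‑dihydro‑1‑benzofuran‑4‑ol (CNP0107857.3)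
Conditions: BCl3 (16 equiv), C6Me5H (24 equiv), CH2Cl2, −78 °C; MeOH then H2O; reverse‑phase HPLC
Reagents that add atoms: none
Why: Lewis acid debenzylation with a cation scavenger, in which BCl3 cleaves all eight benzyl aryl ethers at −78 °C and pentamethylbenzene captures the benzyl cations by Friedel–Crafts alkylation, so the stilbene and the electron‑rich rings are not benzylated, no hydrogenation touches the alkene, and the two trans rings keep their configuration because the C3 centres cannot ionise and any reversible C2–O ionisation recloses to the trans ring.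

## Compound list

1 | 4‑bromo‑2,6‑difluorobenzaldehyde | O=Cc1c(F)cc(Br)cc1F | starting material
2 | 2,6‑bis(benzyloxy)‑4‑bromobenzaldehyde | O=Cc1c(OCc2ccccc2)cc(Br)cc1OCc1ccccc1 | intermediate
3 | 2‑(benzyloxy)‑4‑bromo‑6‑hydroxybenzaldehyde | O=Cc1c(O)cc(Br)cc1OCc1ccccc1 | intermediate
4 | 1,3‑bis(benzyloxy)‑5‑bromobenzene | Brc1cc(OCc2ccccc2)cc(OCc2ccccc2)c1 | starting material
5 | [3,5‑bis(benzyloxy)phenyl]magnesium bromide | Br[Mg]c1cc(OCc2ccccc2)cc(OCc2ccccc2)c1 | intermediate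
6 | rac‑[2‑(benzyloxy)‑4‑bromo‑6‑hydroxyphenyl][3,5‑bis(benzyloxy)phenyl]methanol | OC(c1cc(OCc2ccccc2)cc(OCc2ccccc2)c1)c1c(O)cc(Br)cc1OCc1ccccc1 | intermediate
7 | rac‑3‑(benzyloxy)‑5‑bromo‑2‑{[3,5‑bis(benzyloxy)phenyl](4‑methylbenzenesulfonyl)methyl}phenol | Cc1ccc(cc1)S(=O)(=O)C(c1cc(OCc2ccccc2)cc(OCc2ccccc2)c1)c1c(O)cc(Br)cc1OCc1ccccc1 | intermediate
8 | limonene (one enantiomer; stereocentres of 8, 20 and their sulfur derivatives left unspecified in the SMILES) | CC1=CCC(CC1)C(C)=C | starting material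
9 | 4,7,7‑trimethyl‑6‑thiabicyclo[3.2.1]oct‑3‑ene, isothiocineole | CC1=CCC2CC1SC2(C)C | intermediate
10 | 1,2‑bis(benzyloxy)‑4‑(chloromethyl)benzene | ClCc1ccc(OCc2ccccc2)c(OCc2ccccc2)c1 | starting material
11 | 6‑[3,4‑bis(benzyloxy)benzyl]‑4,7,7‑trimethyl‑6‑thiabicyclo[3.2.1]oct‑3‑en‑6‑ium tetrafluoroborate, benzyl exo | CC1=CCC2CC1[S+](Cc1ccc(OCc3ccccc3)c(OCc3ccccc3)c1)C2(C)C.F[B-](F)(F)F | intermediate
12 | 5‑(benzyloxy)‑3‑bromo‑6‑[3,5‑bis(benzyloxy)benzylidene]cyclohexa‑2,4‑dien‑1‑one (ortho‑quinone methide) | O=C1C=C(Br)C=C(OCc2ccccc2)C1=Cc1cc(OCc2ccccc2)cc(OCc2ccccc2)c1 | intermediate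
13 | [3,4‑bis(benzyloxy)phenyl](4,7,7‑trimethyl‑6‑thiabicyclo[3.2.1]oct‑3‑en‑6‑ium‑6‑yl)methanide (exo sulfonium ylide) | CC1=CCC2CC1[S+]([CH-]c1ccc(OCc3ccccc3)c(OCc3ccccc3)c1)C2(C)C | intermediate
14 | (2S,3S)‑4‑(benzyloxy)‑6‑bromo‑2‑[3,4‑bis(benzyloxy)phenyl]‑3‑[3,5‑bis(benzyloxy)phenyl]‑2,3‑dihydro‑1‑benzofuran (trans) | Brc1cc(OCc2ccccc2)c2c(c1)O[C@H](c1ccc(OCc3ccccc3)c(OCc3ccccc3)c1)[C@H]2c1cc(OCc2ccccc2)cc(OCc2ccccc2)c1 | intermediate
15 | 1‑(benzyloxy)‑4‑ethenylbenzene | C=Cc1ccc(OCc2ccccc2)cc1 | starting material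
16 | 2‑(benzyloxy)‑4‑{(E)‑2‑[4‑(benzyloxy)phenyl]ethenyl}‑6‑hydroxybenzaldehyde | O=Cc1c(O)cc(/C=C/c2ccc(OCc3ccccc3)cc2)cc1OCc1ccccc1 | intermediate
17 | {(2S,3S)‑4‑(benzyloxy)‑2‑[3,4‑bis(benzyloxy)phenyl]‑3‑[3,5‑bis(benzyloxy)phenyl]‑2,3‑dihydro‑1‑benzofuran‑6‑yl}lithium | [Li]c1cc(OCc2ccccc2)c2c(c1)O[C@H](c1ccc(OCc3ccccc3)c(OCc3ccccc3)c1)[C@H]2c1cc(OCc2ccccc2)cc(OCc2ccccc2)c1 | intermediate
18 | [2‑(benzyloxy)‑4‑{(E)‑2‑[4‑(benzyloxy)phenyl]ethenyl}‑6‑hydroxyphenyl]{(2S,3S)‑4‑(benzyloxy)‑2‑[3,4‑bis(benzyloxy)phenyl]‑3‑[3,5‑bis(benzyloxy)phenyl]‑2,3‑dihydro‑1‑benzofuran‑6‑yl}methanol, both carbinol epimers | OC(c1c(O)cc(/C=C/c2ccc(OCc3ccccc3)cc2)cc1OCc1ccccc1)c1cc(OCc2ccccc2)c2c(c1)O[C@H](c1ccc(OCc3ccccc3)c(OCc3ccccc3)c1)[C@H]2c1cc(OCc2ccccc2)cc(OCc2ccccc2)c1 | intermediate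
19 | 3‑(benzyloxy)‑5‑{(E)‑2‑[4‑(benzyloxy)phenyl]ethenyl}‑2‑[{(2S,3S)‑4‑(benzyloxy)‑2‑[3,4‑bis(benzyloxy)phenyl]‑3‑[3,5‑bis(benzyloxy)phenyl]‑2,3‑dihydro‑1‑benzofuran‑6‑yl}(4‑methylbenzenesulfonyl)methyl]phenol, both epimers at the sulfonyl carbon | Cc1ccc(cc1)S(=O)(=O)C(c1c(O)cc(/C=C/c2ccc(OCc3ccccc3)cc2)cc1OCc1ccccc1)c1cc(OCc2ccccc2)c2c(c1)O[C@H](c1ccc(OCc3ccccc3)c(OCc3ccccc3)c1)[C@H]2c1cc(OCc2ccccc2)cc(OCc2ccccc2)c1 | intermediate
20 | limonene (enantiomer of 8) | CC1=CCC(CC1)C(C)=C | starting material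
21 | 4,7,7‑trimethyl‑6‑thiabicyclo[3.2.1]oct‑3‑ene, isothiocineole (enantiomer of 9) | CC1=CCC2CC1SC2(C)C | intermediate
22 | 1‑(benzyloxy)‑4‑(chloromethyl)benzene | ClCc1ccc(OCc2ccccc2)cc1 | starting material
23 | 6‑[4‑(benzyloxy)benzyl]‑4,7,7‑trimethyl‑6‑thiabicyclo[3.2.1]oct‑3‑en‑6‑ium tetrafluoroborate, benzyl exo | CC1=CCC2CC1[S+](Cc1ccc(OCc3ccccc3)cc1)C2(C)C.F[B-](F)(F)F | intermediate
24 | 5‑(benzyloxy)‑3‑{(E)‑2‑[4‑(benzyloxy)phenyl]ethenyl}‑6‑({(2S,3S)‑4‑(benzyloxy)‑2‑[3,4‑bis(benzyloxy)phenyl]‑3‑[3,5‑bis(benzyloxy)phenyl]‑2,3‑dihydro‑1‑benzofuran‑6‑yl}methylidene)cyclohexa‑2,4‑dien‑1‑one (ortho‑quinone methide) | O=C1C=C(/C=C/c2ccc(OCc3ccccc3)cc2)C=C(OCc2ccccc2)C1=Cc1cc(OCc2ccccc2)c2c(c1)O[C@H](c1ccc(OCc3ccccc3)c(OCc3ccccc3)c1)[C@H]2c1cc(OCc2ccccc2)cc(OCc2ccccc2)c1 | intermediate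
25 | [4‑(benzyloxy)phenyl](4,7,7‑trimethyl‑6‑thiabicyclo[3.2.1]oct‑3‑en‑6‑ium‑6‑yl)methanide (exo sulfonium ylide) | CC1=CCC2CC1[S+]([CH-]c1ccc(OCc3ccccc3)cc1)C2(C)C | intermediate
26 | (2R,3R)‑4‑(benzyloxy)‑2‑[4‑(benzyloxy)phenyl]‑6‑{(E)‑2‑[4‑(benzyloxy)phenyl]ethenyl}‑3‑{(2S,3S)‑4‑(benzyloxy)‑2‑[3,4‑bis(benzyloxy)phenyl]‑3‑[3,5‑bis(benzyloxy)phenyl]‑2,3‑dihydro‑1‑benzofuran‑6‑yl}‑2,3‑dihydro‑1‑benzofuran (octabenzyl ether of the target) | C(Oc1ccc(/C=C/c2cc(OCc3ccccc3)c3c(c2)O[C@@H](c2ccc(OCc4ccccc4)cc2)[C@@H]3c2cc(OCc3ccccc3)c3c(c2)O[C@H](c2ccc(OCc4ccccc4)c(OCc4ccccc4)c2)[C@H]3c2cc(OCc3ccccc3)cc(OCc3ccccc3)c2)cc1)c1ccccc1 | intermediate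
27 | (2R,3R)‑3‑[(2S,3S)‑2‑(3,4‑dihydroxyphenyl)‑3‑(3,5‑dihydroxyphenyl)‑4‑hydroxy‑2,3‑dihydro‑1‑benzofuran‑6‑yl]‑2‑(4‑hydroxyphenyl)‑6‑[(E)‑2‑(4‑hydroxyphenyl)ethenyl]‑2,3‑dihydro‑1‑benzofuran‑4‑ol (CNP0107857.3) | Oc1ccc(/C=C/c2cc(O)c3c(c2)O[C@@H](c2ccc(O)cc2)[C@@H]3c2cc(O)c3c(c2)O[C@H](c2ccc(O)c(O)c2)[C@H]3c2cc(O)cc(O)c2)cc1 | target

## Step count and risk

Total step count: 14. Longest linear sequence: 9 steps (steps 1, 2, 3, 4, 7, 9, 10, 13, 14).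

Three steps most likely to fail:

**Step 7 (proposed new annulation).** Risks are O‑benzylation of the phenoxide by the sulfonium salt, dimerisation of the ortho‑quinone methide, and insufficient facial or trans control. The fallback uses known chemistry, sets out from 7 and comes back at 14. Compound 7 is deprotonated with NaH (1.0 equiv, THF, 0 °C) and added at −78 °C to 2‑lithio‑1,3‑dithiane F1 (1.3 equiv, from 1,3‑dithiane and n‑BuLi). On warming to 0 °C the phenoxide expels sulfinate and the formyl anion equivalent adds 1,4 to the ortho‑quinone methide (Corey–Seebach umpolung, conjugate addition), giving racemic 3‑(benzyloxy)‑5‑bromo‑2‑{[3,5‑bis(benzyloxy)phenyl](1,3‑dithian‑2‑yl)methyl}phenol F2. Dithioacetal hydrolysis (MeI, CaCO3, MeCN/H2O, 45 °C) gives the aldehyde, which rests as the lactol 4‑(benzyloxy)‑3‑[3,5‑bis(benzyloxy)phenyl]‑6‑bromo‑2,3‑dihydro‑1‑benzofuran‑2‑ol F3. [3,4‑Bis(benzyloxy)phenyl]magnesium bromide F4 (2.2 equiv, from commercial 4‑bromo‑1,2‑bis(benzyloxy)benzene and Mg, THF, 0 °C) opens the lactol and adds to the aldehyde, giving the diol 3‑(benzyloxy)‑5‑bromo‑2‑{2‑[3,4‑bis(benzyloxy)phenyl]‑1‑[3,5‑bis(benzyloxy)phenyl]‑2‑hydroxyethyl}phenol F5. Acid‑catalysed cyclodehydration (p‑TsOH 5 mol%, CH2Cl2, 0 °C) through the para‑alkoxybenzyl cation closes the trans‑2,3‑diaryl ring as the racemate. Preparative chiral SFC then separates 14 from its enantiomer (2R,3R)‑4‑(benzyloxy)‑6‑bromo‑2‑[3,4‑bis(benzyloxy)phenyl]‑3‑[3,5‑bis(benzyloxy)phenyl]‑2,3‑dihydro‑1‑benzofuran F6.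

**Step 9 (aryllithium addition).** Risks are base‑induced opening of the dihydrofuran ring (deprotonation at C3 and loss of phenoxide), poor solubility of the sodium phenoxide of 16 at low temperature, and butylation of 17. The fallback avoids strongly basic organometallics, sets out from 14 and comes back at 18. Miyaura borylation of 14 (B2pin2, Pd(dppf)Cl2, KOAc, dioxane, 90 °C) gives the pinacol boronate (2S,3S)‑4‑(benzyloxy)‑2‑[3,4‑bis(benzyloxy)phenyl]‑3‑[3,5‑bis(benzyloxy)phenyl]‑6‑(4,4,5,5‑tetramethyl‑1,3,2‑dioxaborolan‑2‑yl)‑2,3‑dihydro‑1‑benzofuran F7. Rhodium‑catalysed 1,2‑addition of F7 to the unprotected aldehyde 16 ([RhCl(cod)]2, P(t‑Bu)3, aq KOH, dioxane, 60 °C) then gives 18.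

**Step 13 (proposed new annulation, second use).** Risks are those of step 7 on a larger and more hindered ortho‑quinone methide. The fallback uses known chemistry, sets out from 19 and comes back at 26. Compound 19 is deprotonated with NaH and added at −78 °C to 2‑lithio‑1,3‑dithiane F1 (1.3 equiv); warming to 0 °C gives 3‑(benzyloxy)‑5‑{(E)‑2‑[4‑(benzyloxy)phenyl]ethenyl}‑2‑[{(2S,3S)‑4‑(benzyloxy)‑2‑[3,4‑bis(benzyloxy)phenyl]‑3‑[3,5‑bis(benzyloxy)phenyl]‑2,3‑dihydro‑1‑benzofuran‑6‑yl}(1,3‑dithian‑2‑yl)methyl]phenol F8 as both epimers. Hydrolysis (MeI, CaCO3, MeCN/H2O, 45 °C, dark) gives the lactol 4‑(benzyloxy)‑6‑{(E)‑2‑[4‑(benzyloxy)phenyl]ethenyl}‑3‑{(2S,3S)‑4‑(benzyloxy)‑2‑[3,4‑bis(benzyloxy)phenyl]‑3‑[3,5‑bis(benzyloxy)phenyl]‑2,3‑dihydro‑1‑benzofuran‑6‑yl}‑2,3‑dihydro‑1‑benzofuran‑2‑ol F9. [4‑(Benzyloxy)phenyl]magnesium bromide F10 (2.2 equiv, from commercial 1‑(benzyloxy)‑4‑bromobenzene and Mg, THF, 0 °C) gives the diol 3‑(benzyloxy)‑5‑{(E)‑2‑[4‑(benzyloxy)phenyl]ethenyl}‑2‑{2‑[4‑(benzyloxy)phenyl]‑1‑[(2S,3S)‑4‑(benzyloxy)‑2‑[3,4‑bis(benzyloxy)phenyl]‑3‑[3,5‑bis(benzyloxy)phenyl]‑2,3‑dihydro‑1‑benzofuran‑6‑yl]‑2‑hydroxyethyl}phenol F11. Cyclodehydration (p‑TsOH 5 mol%, CH2Cl2, 0 °C; mild enough to leave the stilbene alone) gives the two trans‑ring diastereomers. Because the unit B ring is already a single enantiomer, these are separated on silica or by ordinary preparative HPLC into 26 and (2S,3S)‑4‑(benzyloxy)‑2‑[4‑(benzyloxy)phenyl]‑6‑{(E)‑2‑[4‑(benzyloxy)phenyl]ethenyl}‑3‑{(2S,3S)‑4‑(benzyloxy)‑2‑[3,4‑bis(benzyloxy)phenyl]‑3‑[3,5‑bis(benzyloxy)phenyl]‑2,3‑dihydro‑1‑benzofuran‑6‑yl}‑2,3‑dihydro‑1‑benzofuran F12.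

## Further compounds

F1 | step 7 | 2‑lithio‑1,3‑dithiane | [Li]C1SCCCS1
F2 | step 7 | rac‑3‑(benzyloxy)‑5‑bromo‑2‑{[3,5‑bis(benzyloxy)phenyl](1,3‑dithian‑2‑yl)methyl}phenol | Oc1cc(Br)cc(OCc2ccccc2)c1C(C1SCCCS1)c1cc(OCc2ccccc2)cc(OCc2ccccc2)c1
F3 | step 7 | rac‑4‑(benzyloxy)‑3‑[3,5‑bis(benzyloxy)phenyl]‑6‑bromo‑2,3‑dihydro‑1‑benzofuran‑2‑ol (lactol, anomer mixture) | OC1Oc2cc(Br)cc(OCc3ccccc3)c2C1c1cc(OCc2ccccc2)cc(OCc2ccccc2)c1
F4 | step 7 | [3,4‑bis(benzyloxy)phenyl]magnesium bromide | Br[Mg]c1ccc(OCc2ccccc2)c(OCc2ccccc2)c1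
F5 | step 7 | rac‑3‑(benzyloxy)‑5‑bromo‑2‑{2‑[3,4‑bis(benzyloxy)phenyl]‑1‑[3,5‑bis(benzyloxy)phenyl]‑2‑hydroxyethyl}phenol (diastereomer mixture) | OC(c1ccc(OCc2ccccc2)c(OCc2ccccc2)c1)C(c1cc(OCc2ccccc2)cc(OCc2ccccc2)c1)c1c(O)cc(Br)cc1OCc1ccccc1
F6 | step 7 | (2R,3R)‑4‑(benzyloxy)‑6‑bromo‑2‑[3,4‑bis(benzyloxy)phenyl]‑3‑[3,5‑bis(benzyloxy)phenyl]‑2,3‑dihydro‑1‑benzofuran (enantiomer of 14) | Brc1cc(OCc2ccccc2)c2c(c1)O[C@@H](c1ccc(OCc3ccccc3)c(OCc3ccccc3)c1)[C@@H]2c1cc(OCc2ccccc2)cc(OCc2ccccc2)c1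
F7 | step 9 | (2S,3S)‑4‑(benzyloxy)‑2‑[3,4‑bis(benzyloxy)phenyl]‑3‑[3,5‑bis(benzyloxy)phenyl]‑6‑(4,4,5,5‑tetramethyl‑1,3,2‑dioxaborolan‑2‑yl)‑2,3‑dihydro‑1‑benzofuran | CC1(C)OB(OC1(C)C)c1cc(OCc2ccccc2)c2c(c1)O[C@H](c1ccc(OCc3ccccc3)c(OCc3ccccc3)c1)[C@H]2c1cc(OCc2ccccc2)cc(OCc2ccccc2)c1
F8 | step 13 | 3‑(benzyloxy)‑5‑{(E)‑2‑[4‑(benzyloxy)phenyl]ethenyl}‑2‑[{(2S,3S)‑4‑(benzyloxy)‑2‑[3,4‑bis(benzyloxy)phenyl]‑3‑[3,5‑bis(benzyloxy)phenyl]‑2,3‑dihydro‑1‑benzofuran‑6‑yl}(1,3‑dithian‑2‑yl)methyl]phenol (both epimers) | Oc1cc(/C=C/c2ccc(OCc3ccccc3)cc2)cc(OCc2ccccc2)c1C(C1SCCCS1)c1cc(OCc2ccccc2)c2c(c1)O[C@H](c1ccc(OCc3ccccc3)c(OCc3ccccc3)c1)[C@H]2c1cc(OCc2ccccc2)cc(OCc2ccccc2)c1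
F9 | step 13 | 4‑(benzyloxy)‑6‑{(E)‑2‑[4‑(benzyloxy)phenyl]ethenyl}‑3‑{(2S,3S)‑4‑(benzyloxy)‑2‑[3,4‑bis(benzyloxy)phenyl]‑3‑[3,5‑bis(benzyloxy)phenyl]‑2,3‑dihydro‑1‑benzofuran‑6‑yl}‑2,3‑dihydro‑1‑benzofuran‑2‑ol (lactol, epimer mixture) | OC1Oc2cc(/C=C/c3ccc(OCc4ccccc4)cc3)cc(OCc3ccccc3)c2C1c1cc(OCc2ccccc2)c2c(c1)O[C@H](c1ccc(OCc3ccccc3)c(OCc3ccccc3)c1)[C@H]2c1cc(OCc2ccccc2)cc(OCc2ccccc2)c1
F10 | step 13 | [4‑(benzyloxy)phenyl]magnesium bromide | Br[Mg]c1ccc(OCc2ccccc2)cc1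
F11 | step 13 | 3‑(benzyloxy)‑5‑{(E)‑2‑[4‑(benzyloxy)phenyl]ethenyl}‑2‑{2‑[4‑(benzyloxy)phenyl]‑1‑[(2S,3S)‑4‑(benzyloxy)‑2‑[3,4‑bis(benzyloxy)phenyl]‑3‑[3,5‑bis(benzyloxy)phenyl]‑2,3‑dihydro‑1‑benzofuran‑6‑yl]‑2‑hydroxyethyl}phenol (epimer mixture) | OC(c1ccc(OCc2ccccc2)cc1)C(c1c(O)cc(/C=C/c2ccc(OCc3ccccc3)cc2)cc1OCc1ccccc1)c1cc(OCc2ccccc2)c2c(c1)O[C@H](c1ccc(OCc3ccccc3)c(OCc3ccccc3)c1)[C@H]2c1cc(OCc2ccccc2)cc(OCc2ccccc2)c1
F12 | step 13 | (2S,3S)‑4‑(benzyloxy)‑2‑[4‑(benzyloxy)phenyl]‑6‑{(E)‑2‑[4‑(benzyloxy)phenyl]ethenyl}‑3‑{(2S,3S)‑4‑(benzyloxy)‑2‑[3,4‑bis(benzyloxy)phenyl]‑3‑[3,5‑bis(benzyloxy)phenyl]‑2,3‑dihydro‑1‑benzofuran‑6‑yl}‑2,3‑dihydro‑1‑benzofuran (diastereomer of 26) | C(Oc1ccc(/C=C/c2cc(OCc3ccccc3)c3c(c2)O[C@H](c2ccc(OCc4ccccc4)cc2)[C@H]3c2cc(OCc3ccccc3)c3c(c2)O[C@H](c2ccc(OCc4ccccc4)c(OCc4ccccc4)c2)[C@H]3c2cc(OCc3ccccc3)cc(OCc3ccccc3)c2)cc1)c1ccccc1
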